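A direct plan would close ring C by a chiral-acid-catalysed oxa-[4+2] cycloaddition of the ortho-quinone methide A2 (from benzylic alcohol A1) with the Z-enol ester A3 and would then debenzylate the adduct A4. Its weakest steps would be:
- the cycloaddition itself, because an enol ester as 2π partner and a methylene-unsubstituted quinone methide are without precedent, and A2 would also alkylate ring A of A1;
- the Z-selective hydro-acyloxylation of the arylacetylene giving A3, because the cis relation of C2 and C3 would rest on an easily eroded alkene geometry;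
- the stoichiometry-controlled dibenzylation leading to A1, because of ether mixtures and C-benzylation.

The new route treats C2 and C3 as one problem at the ketone oxidation level. Racemic tetra-O-benzylflavan-3-one is assembled without stereocontrol (aryl propargyl ether, then gold-catalysed alkyne oxidation that closes ring C at C4–C4a). Because its C2–H is flanked by the ketone, ring B and O1, the two enantiomers interconvert through the enolate, and a dynamic kinetic asymmetric hydrogenation funnels them into the single cis-(2R,3R) alcohol: one catalytic operation sets both stereocentres, relative and absolute. No quinone methide, no geometrically pure enol ester and no partial benzylation of a polyphenol are needed; the syringoyl group is attached afterwards as a hydrogenolysable carbonate-protected acid.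

Key step: step 4

Assumption: 3,4-bis(benzyloxy)benzaldehyde and 3,5-bis(benzyloxy)phenol are taken as commercial, and the (S)-xylbinap/(S)-daipen catalyst is assumed, by analogy with 2-alkoxycyclohexanones, to add hydride to the Si face of C3; if the opposite sense were found, its mirror image would be used.

Step 1
Reactants: 1 3,4-bis(benzyloxy)benzaldehyde
Product: 2 racemic 1-[3,4-bis(benzyloxy)phenyl]prop-2-yn-1-ol
Conditions: HC≡CMgBr (1.3 equiv, 0.5 M in THF), THF, 0 °C to rt; aq NH4Cl work-up
Reagents that add atoms: ethynylmagnesium bromide, C#C[Mg]Br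
Why: Grignard 1,2-addition of the acetylide to the aryl aldehyde should give the secondary propargylic alcohol, whose new stereocentre is left racemic on purpose because it is equilibrated later at the ketone stage.

Step 2
Reactants: 2 racemic 1-[3,4-bis(benzyloxy)phenyl]prop-2-yn-1-ol; 3 3,5-bis(benzyloxy)phenol
Product: 4 racemic 1,3-bis(benzyloxy)-5-({1-[3,4-bis(benzyloxy)phenyl]prop-2-yn-1-yl}oxy)benzene
Conditions: PPh3 (1.3 equiv), DIAD (1.3 equiv), toluene/THF, 0 °C to rt
Reagents that add atoms: none
Why: Mitsunobu etherification, in which the phenol protonates the betaine and its phenoxide oxygen displaces the oxyphosphonium group at the propargylic carbon, should form the O1–C2 bond, O-alkylation being favoured at low temperature in a weakly polar medium and the stereocentre staying racemic.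

Step 3
Reactants: 4 racemic 1,3-bis(benzyloxy)-5-({1-[3,4-bis(benzyloxy)phenyl]prop-2-yn-1-yl}oxy)benzene
Product: 5 racemic 5,7-bis(benzyloxy)-2-[3,4-bis(benzyloxy)phenyl]-2H-chromen-3(4H)-one (tetra-O-benzylflavan-3-one)
Conditions: (Me4tBuXPhos)AuNTf2 (5 mol %; Me4tBuXPhos = di-tert-butyl(2',4',6'-triisopropyl-3,4,5,6-tetramethylbiphenyl-2-yl)phosphine), 2,6-dichloropyridine N-oxide (1.3 equiv), 1,2-dichloroethane, rt
Reagents that add atoms: 2,6-dichloropyridine N-oxide, [O-][n+]1c(Cl)cccc1Cl
Why: Gold-catalysed alkyne oxidation and cyclisation, the established chroman-3-one synthesis from aryl propargyl ethers, in which the N-oxide adds to the internal carbon of the gold-activated terminal alkyne, loss of the pyridine leaves a catalyst-bound α-oxo gold carbene, and the trioxygenated ring A attacks it ortho to the ether oxygen (both ortho positions are equivalent), should close ring C at C4–C4a with C3 as the ketone.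

Step 4
Reactants: 5 racemic 5,7-bis(benzyloxy)-2-[3,4-bis(benzyloxy)phenyl]-2H-chromen-3(4H)-one
Product: 6 (2R,3R)-5,7-bis(benzyloxy)-2-[3,4-bis(benzyloxy)phenyl]-3,4-dihydro-2H-chromen-3-ol (tetra-O-benzyl-(−)-epicatechin)
Conditions: trans-RuCl2[(S)-xylbinap][(S)-daipen] (1 mol %), KOtBu (10 mol %), H2 (10 atm), i-PrOH/toluene (1:1), 25 °C, degassed
Reagents that add atoms: none
Why: Alkoxide reversibly removes the C2 proton, which is acidified at once by the C3 ketone, ring B and O1, so (2R)- and (2S)-5 interconvert through the achiral enolate faster than either is reduced, while the ruthenium hydride with its N–H ligand transfers hydride and proton to C3=O through an outer-sphere six-membered transition state. The closest known reaction type is the Noyori asymmetric hydrogenation with dynamic kinetic resolution of racemic 2-aryl-, 2-alkoxy- and 2-aryloxy-cycloalkanones to cis alcohols. No ring is closed here, ring C being already in place, and the only bond formed at carbon is C3–H. C3 is controlled by the catalyst, which should add hydride to the Si face of the carbonyl, and C2 by the catalyst's selection of the ketone enantiomer whose ring B aryl group lies on the face away from the incoming hydride, which gives the 2,3-cis and hence the (2R,3R) arrangement. The step needs racemisation faster than reduction (secured by the triply activated C2–H), discrimination between the two ketone enantiomers (secured by the branched C2 on one flank of the carbonyl against the bare C4 methylene on the other) and cis selectivity (secured by the steric bias of the 2-aryl group, the same bias that bulky hydride reagents follow on this ring), while enolisation toward C4 is harmless because C4 is not stereogenic. Once reduced, the alcohol has no acidic C2–H left, so the configuration is locked, and the benzyl ethers are inert to the catalyst.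

Step 5
Reactants: 7 syringic acid (4-hydroxy-3,5-dimethoxybenzoic acid)
Product: 8 4-{[(benzyloxy)carbonyl]oxy}-3,5-dimethoxybenzoic acid
Conditions: benzyl chloroformate (1.2 equiv), NaOH (2.2 equiv), THF/H2O, 0 °C; then aq HCl to pH 2
Reagents that add atoms: benzyl chloroformate, O=C(Cl)OCc1ccccc1
Why: Schotten–Baumann acylation of the phenoxide of the dianion should give the aryl benzyl carbonate, the classical carbonate protection of phenolic acids, any mixed anhydride at the carboxylate being hydrolysed on work-up and the acid being recovered on acidification.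

Step 6
Reactants: 6 (2R,3R)-5,7-bis(benzyloxy)-2-[3,4-bis(benzyloxy)phenyl]-3,4-dihydro-2H-chromen-3-ol; 8 4-{[(benzyloxy)carbonyl]oxy}-3,5-dimethoxybenzoic acid
Product: 9 (2R,3R)-5,7-bis(benzyloxy)-2-[3,4-bis(benzyloxy)phenyl]-3,4-dihydro-2H-chromen-3-yl 4-{[(benzyloxy)carbonyl]oxy}-3,5-dimethoxybenzoate
Conditions: DCC (1.5 equiv), DMAP (0.2 equiv), CH2Cl2, 0 °C to rt
Reagents that add atoms: none
Why: Steglich esterification acylates the C3 hydroxyl at oxygen, so both stereocentres are retained, and the aryl carbonate and the benzyl ethers should be inert to the carbodiimide and DMAP.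

Step 7
Reactants: 9 (2R,3R)-5,7-bis(benzyloxy)-2-[3,4-bis(benzyloxy)phenyl]-3,4-dihydro-2H-chromen-3-yl 4-{[(benzyloxy)carbonyl]oxy}-3,5-dimethoxybenzoate
Product: 10 (2R,3R)-2-(3,4-dihydroxyphenyl)-5,7-dihydroxy-3,4-dihydro-2H-chromen-3-yl 4-hydroxy-3,5-dimethoxybenzoate
Conditions: H2 (1 atm), Pd(OH)2/C, THF/MeOH, rt, stopped when hydrogen uptake ends
Reagents that add atoms: none
Why: Palladium-catalysed hydrogenolysis should cleave the four benzyl ethers and the benzyl carbonate (which then loses CO2) under neutral conditions, leaving the aryl ester, the two methyl ethers, the C2–O1 bond and both stereocentres untouched.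

Compound list
1 | 3,4-bis(benzyloxy)benzaldehyde | O=Cc1ccc(OCc2ccccc2)c(OCc2ccccc2)c1 | starting material
2 | racemic 1-[3,4-bis(benzyloxy)phenyl]prop-2-yn-1-ol | C#CC(O)c1ccc(OCc2ccccc2)c(OCc2ccccc2)c1 | intermediate
3 | 3,5-bis(benzyloxy)phenol | Oc1cc(OCc2ccccc2)cc(OCc2ccccc2)c1 | starting material
4 | racemic 1,3-bis(benzyloxy)-5-({1-[3,4-bis(benzyloxy)phenyl]prop-2-yn-1-yl}oxy)benzene | C#CC(Oc1cc(OCc2ccccc2)cc(OCc2ccccc2)c1)c1ccc(OCc2ccccc2)c(OCc2ccccc2)c1 | intermediate
5 | racemic 5,7-bis(benzyloxy)-2-[3,4-bis(benzyloxy)phenyl]-2H-chromen-3(4H)-one | O=C1Cc2c(OCc3ccccc3)cc(OCc3ccccc3)cc2OC1c1ccc(OCc2ccccc2)c(OCc2ccccc2)c1 | intermediate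
6 | (2R,3R)-5,7-bis(benzyloxy)-2-[3,4-bis(benzyloxy)phenyl]-3,4-dihydro-2H-chromen-3-ol | O[C@@H]1Cc2c(OCc3ccccc3)cc(OCc3ccccc3)cc2O[C@@H]1c1ccc(OCc2ccccc2)c(OCc2ccccc2)c1 | intermediate
7 | syringic acid (4-hydroxy-3,5-dimethoxybenzoic acid) | COc1cc(C(=O)O)cc(OC)c1O | starting material
8 | 4-{[(benzyloxy)carbonyl]oxy}-3,5-dimethoxybenzoic acid | COc1cc(C(=O)O)cc(OC)c1OC(=O)OCc1ccccc1 | intermediate
9 | (2R,3R)-5,7-bis(benzyloxy)-2-[3,4-bis(benzyloxy)phenyl]-3,4-dihydro-2H-chromen-3-yl 4-{[(benzyloxy)carbonyl]oxy}-3,5-dimethoxybenzoate | COc1cc(C(=O)O[C@@H]2Cc3c(OCc4ccccc4)cc(OCc4ccccc4)cc3O[C@@H]2c2ccc(OCc3ccccc3)c(OCc3ccccc3)c2)cc(OC)c1OC(=O)OCc1ccccc1 | intermediate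
10 | (2R,3R)-2-(3,4-dihydroxyphenyl)-5,7-dihydroxy-3,4-dihydro-2H-chromen-3-yl 4-hydroxy-3,5-dimethoxybenzoate | COc1cc(C(=O)O[C@@H]2Cc3c(O)cc(O)cc3O[C@@H]2c2ccc(O)c(O)c2)cc(OC)c1O | target

Total step count: 7. Longest linear sequence: 6 steps (steps 1, 2, 3, 4, 6 and 7).

Steps most likely to fail

Step 4 (dynamic kinetic hydrogenation). The catalyst may discriminate poorly between the interconverting ketone enantiomers, cis selectivity may be incomplete, or the enolisable ketone may degrade under alkoxide before it is reduced. Fallback: setting out from 5, substrate-controlled reduction with LiBH(s-Bu)3 in THF at −78 °C, hydride arriving anti to the 2-aryl group, would give the racemic cis alcohol, rac-(2R,3R/2S,3S)-5,7-bis(benzyloxy)-2-[3,4-bis(benzyloxy)phenyl]-3,4-dihydro-2H-chromen-3-ol F1. Its enantiomers would be separated by preparative chromatography on a chiral stationary phase; the (2R,3R) isomer is 6, where the route is rejoined, and the (2S,3S)-5,7-bis(benzyloxy)-2-[3,4-bis(benzyloxy)phenyl]-3,4-dihydro-2H-chromen-3-ol F2 would be set aside.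

Step 3 (gold-catalysed oxidation and cyclisation). Ring A is so electron-rich that direct 6-endo hydroarylation of the gold-activated alkyne may outrun attack of the N-oxide, ring B may capture the carbene, or the doubly activated propargylic C–O bond may ionise. Fallback: setting out from 4, the hydroarylation would be made the intended path (Ph3PAuNTf2, CH2Cl2, rt) to give the flav-3-ene, racemic 5,7-bis(benzyloxy)-2-[3,4-bis(benzyloxy)phenyl]-2H-chromene F3. Hydroboration–oxidation (BH3·THF, then NaOH/H2O2), with boron adding to C3 anti to the 2-aryl group, would give the racemic 2,3-trans alcohol, rac-(2R,3S/2S,3R)-5,7-bis(benzyloxy)-2-[3,4-bis(benzyloxy)phenyl]-3,4-dihydro-2H-chromen-3-ol F4. Dess–Martin oxidation of F4 in CH2Cl2 would return to ketone 5.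

Step 2 (Mitsunobu etherification). Ionisation of the oxyphosphonium ion at the doubly activated carbinol carbon may divert the ambident phenoxide to C-alkylation on ring A. Fallback: setting out from 2, acetylation (Ac2O, pyridine) would give the propargylic acetate, racemic 1-[3,4-bis(benzyloxy)phenyl]prop-2-yn-1-yl acetate F5. Copper-catalysed propargylic substitution with phenol 3 (CuOTf·½C6H6, an achiral pybox ligand, i-Pr2NEt, MeOH, 0 °C) runs through a copper allenylidene that the phenoxide oxygen attacks at the γ-carbon, and would return to ether 4.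

Further compounds
F1 | step 4 | rac-(2R,3R/2S,3S)-5,7-bis(benzyloxy)-2-[3,4-bis(benzyloxy)phenyl]-3,4-dihydro-2H-chromen-3-ol (racemic cis alcohol) | O[C@@H]1Cc2c(OCc3ccccc3)cc(OCc3ccccc3)cc2O[C@@H]1c1ccc(OCc2ccccc2)c(OCc2ccccc2)c1.O[C@H]1Cc2c(OCc3ccccc3)cc(OCc3ccccc3)cc2O[C@H]1c1ccc(OCc2ccccc2)c(OCc2ccccc2)c1
F2 | step 4 | (2S,3S)-5,7-bis(benzyloxy)-2-[3,4-bis(benzyloxy)phenyl]-3,4-dihydro-2H-chromen-3-ol | O[C@H]1Cc2c(OCc3ccccc3)cc(OCc3ccccc3)cc2O[C@H]1c1ccc(OCc2ccccc2)c(OCc2ccccc2)c1
F3 | step 3 | racemic 5,7-bis(benzyloxy)-2-[3,4-bis(benzyloxy)phenyl]-2H-chromene | C1=Cc2c(OCc3ccccc3)cc(OCc3ccccc3)cc2OC1c1ccc(OCc2ccccc2)c(OCc2ccccc2)c1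
F4 | step 3 | rac-(2R,3S/2S,3R)-5,7-bis(benzyloxy)-2-[3,4-bis(benzyloxy)phenyl]-3,4-dihydro-2H-chromen-3-ol (racemic trans alcohol) | O[C@H]1Cc2c(OCc3ccccc3)cc(OCc3ccccc3)cc2O[C@@H]1c1ccc(OCc2ccccc2)c(OCc2ccccc2)c1.O[C@@H]1Cc2c(OCc3ccccc3)cc(OCc3ccccc3)cc2O[C@H]1c1ccc(OCc2ccccc2)c(OCc2ccccc2)c1
F5 | step 2 | racemic 1-[3,4-bis(benzyloxy)phenyl]prop-2-yn-1-yl acetate | C#CC(OC(C)=O)c1ccc(OCc2ccccc2)c(OCc2ccccc2)c1
A1 | direct plan | 3,5-bis(benzyloxy)-2-(hydroxymethyl)phenol | OCc1c(O)cc(OCc2ccccc2)cc1OCc1ccccc1
A2 | direct plan | 3,5-bis(benzyloxy)-6-methylidenecyclohexa-2,4-dien-1-one | C=C1C(=O)C=C(OCc2ccccc2)C=C1OCc1ccccc1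
A3 | direct plan | (Z)-2-[3,4-bis(benzyloxy)phenyl]ethenyl 4-(benzyloxy)-3,5-dimethoxybenzoate | COc1cc(C(=O)O/C=C\c2ccc(OCc3ccccc3)c(OCc3ccccc3)c2)cc(OC)c1OCc1ccccc1
A4 | direct plan | (2R,3R)-5,7-bis(benzyloxy)-2-[3,4-bis(benzyloxy)phenyl]-3,4-dihydro-2H-chromen-3-yl 4-(benzyloxy)-3,5-dimethoxybenzoate | COc1cc(C(=O)O[C@@H]2Cc3c(OCc4ccccc4)cc(OCc4ccccc4)cc3O[C@@H]2c2ccc(OCc3ccccc3)c(OCc3ccccc3)c2)cc(OC)c1OCc1ccccc1
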